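**Retrosynthetic overview**
- Target 24 is traced back, through ether cleavage and Fries butyrylation at B5, to phenol 21, whose ring B is a 3,5-diethoxyphenol carrying both protected outer rings.
- Ring B of 21 is opened by a cyclobutenone–alkyne benzannulation into 3-ethoxycyclobutenone 16 (supplies B3, B4, B5, B6 and the ring C arm) and ynol ether 10 (supplies B1, B2 and the ring A arm); the bonds are B6–B1, B2–B3 and B5–B6.
- 16 comes from ynol ether 15 and ketene; 10 and 15 come from bromomethyl dienones 9 and 14 by Stille coupling with stannane 3; 9 and 14 come from acylphloroglucinols 6 and 11 by C-trimethylation, O-methylation and allylic bromination.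
- Rings A and C are made first as dearomatised acylphloroglucinols; ring B is formed last, between them. The target has no stereocentre.
- Feature used: ring B is a hexasubstituted benzene with oxygen on B2, B4, B6 and carbon on B1, B3, B5. A vinylketene (two oxygens) and an alkoxyalkyne (one oxygen) give exactly this alternation, with both CH2 arms already attached.

Key step: step 12

Assumption: double O-methylation of each 2-acyl-4,4,6-trimethylcyclohexane-1,3,5-trione is drawn as the cross-conjugated 3,5-dimethoxy-2,5-dienone; a linear dienone isomer would carry the same allylic methyl group and masked oxygens through every later step and converge at the final ether cleavage.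

Naming shorthand: "ring A arm" is the (5-butanoyl-2,4-dimethoxy-3,3-dimethyl-6-oxocyclohexa-1,4-dien-1-yl)methyl group; "ring C arm" is the (5-acetyl-2,4-dimethoxy-3,3-dimethyl-6-oxocyclohexa-1,4-dien-1-yl)methyl group.

**Step 1**
Reactants: 1 ethoxyacetylene
Product: 3 tributyl(ethoxyethynyl)stannane, via lithium ethoxyacetylide 2 (not isolated)
Conditions: n-BuLi, THF, −78 °C; then Bu3SnCl, −78 °C → rt
Reagents that add atoms: tributyltin chloride, CCCC[Sn](CCCC)(CCCC)Cl
Why: Deprotonation of the terminal alkyne and stannylation of the lithium acetylide at tin (salt metathesis) should give the distillable alkynylstannane.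

**Step 2**
Reactants: 4 phloroglucinol (anhydrous); 5 butyryl chloride
Product: 6 1-(2,4,6-trihydroxyphenyl)butan-1-one
Conditions: AlCl3 (promoter, excess), PhNO2–CH2Cl2, rt → 40 °C; ice/aq. HCl
Reagents that add atoms: none
Why: Friedel–Crafts acylation of the symmetric triol, which should stop after one acyl group because the ketone deactivates the ring.

**Step 3**
Reactants: 6 1-(2,4,6-trihydroxyphenyl)butan-1-one
Product: 7 2-butanoyl-3,5-dihydroxy-4,4,6-trimethylcyclohexa-2,5-dien-1-one
Conditions: NaOMe (4.5 equiv), MeI (3.2 equiv), MeOH, 0 °C → rt; aq. HCl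
Reagents that add atoms: iodomethane, CI
Why: Dearomatising C-methylation of an acylphloroglucinol (enolate C-alkylation, favoured over O-alkylation in methanol), with limiting iodomethane to hold the sequence at the trimethyl stage; the tetramethyl by-product would be removed by chromatography.

**Step 4**
Reactants: 7 2-butanoyl-3,5-dihydroxy-4,4,6-trimethylcyclohexa-2,5-dien-1-one
Product: 8 2-butanoyl-3,5-dimethoxy-4,4,6-trimethylcyclohexa-2,5-dien-1-one
Conditions: TMSCHN2 (4 equiv), toluene–MeOH 4:1, 0 °C → rt
Reagents that add atoms: (trimethylsilyl)diazomethane, C[Si](C)(C)C=[N+]=[N-]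
Why: Diazoalkane O-methylation of the two acidic enols of the β-triketone; no base is present, so C-methylation at C6 should not compete.

**Step 5**
Reactants: 8 2-butanoyl-3,5-dimethoxy-4,4,6-trimethylcyclohexa-2,5-dien-1-one
Product: 9 2-(bromomethyl)-6-butanoyl-3,5-dimethoxy-4,4-dimethylcyclohexa-2,5-dien-1-one
Conditions: NBS (1.05 equiv), AIBN (5 mol%), PhCF3, 80 °C
Reagents that add atoms: N-bromosuccinimide, O=C1CCC(=O)N1Br
Why: Wohl–Ziegler bromination, selective for the C6 methyl group because its radical is allylic and delocalised into the β-methoxy enone, whereas the gem-dimethyl, O-methyl and butanoyl C–H bonds are stronger.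

**Step 6**
Reactants: 9 2-(bromomethyl)-6-butanoyl-3,5-dimethoxy-4,4-dimethylcyclohexa-2,5-dien-1-one; 3 tributyl(ethoxyethynyl)stannane
Product: 10 2-butanoyl-6-(3-ethoxyprop-2-yn-1-yl)-3,5-dimethoxy-4,4-dimethylcyclohexa-2,5-dien-1-one
Conditions: Pd2(dba)3 (2.5 mol%), AsPh3 (10 mol%), THF, 40 °C; chromatography on Et3N-deactivated silica
Reagents that add atoms: none
Why: Stille coupling of an allylic bromide with an alkynylstannane (oxidative addition to zerovalent palladium, alkynyl transfer from tin, reductive elimination at the unhindered CH2); the neutral conditions should leave both ketones and the enol ethers untouched and avoid base-induced isomerisation of the ynol ether to an allenyl ether, which a lithium acetylide would risk.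

**Step 7**
Reactants: 11 1-(2,4,6-trihydroxyphenyl)ethan-1-one (commercial, dried)
Product: 12 2-acetyl-3,5-dihydroxy-4,4,6-trimethylcyclohexa-2,5-dien-1-one
Conditions: NaOMe (4.5 equiv), MeI (3.2 equiv), MeOH, 0 °C → rt; aq. HCl
Reagents that add atoms: iodomethane, CI
Why: The same dearomatising C-methylation of an acylphloroglucinol as in step 3.

**Step 8**
Reactants: 12 2-acetyl-3,5-dihydroxy-4,4,6-trimethylcyclohexa-2,5-dien-1-one
Product: 13 2-acetyl-3,5-dimethoxy-4,4,6-trimethylcyclohexa-2,5-dien-1-one
Conditions: TMSCHN2 (4 equiv), toluene–MeOH 4:1, 0 °C → rt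
Reagents that add atoms: (trimethylsilyl)diazomethane, C[Si](C)(C)C=[N+]=[N-]
Why: Diazoalkane O-methylation of both enols, as in step 4.

**Step 9**
Reactants: 13 2-acetyl-3,5-dimethoxy-4,4,6-trimethylcyclohexa-2,5-dien-1-one
Product: 14 2-acetyl-6-(bromomethyl)-3,5-dimethoxy-4,4-dimethylcyclohexa-2,5-dien-1-one
Conditions: NBS (1.05 equiv), AIBN (5 mol%), PhCF3, 80 °C
Reagents that add atoms: N-bromosuccinimide, O=C1CCC(=O)N1Br
Why: Wohl–Ziegler bromination at the allylic C6 methyl group, as in step 5; the acetyl methyl gives a less stabilised radical and should react more slowly.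

**Step 10**
Reactants: 14 2-acetyl-6-(bromomethyl)-3,5-dimethoxy-4,4-dimethylcyclohexa-2,5-dien-1-one; 3 tributyl(ethoxyethynyl)stannane
Product: 15 2-acetyl-6-(3-ethoxyprop-2-yn-1-yl)-3,5-dimethoxy-4,4-dimethylcyclohexa-2,5-dien-1-one
Conditions: Pd2(dba)3 (2.5 mol%), AsPh3 (10 mol%), THF, 40 °C; chromatography on Et3N-deactivated silica
Reagents that add atoms: none
Why: Stille coupling of the allylic bromide with the alkynylstannane, as in step 6.

**Step 11**
Reactants: 15 2-acetyl-6-(3-ethoxyprop-2-yn-1-yl)-3,5-dimethoxy-4,4-dimethylcyclohexa-2,5-dien-1-one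
Product: 16 2-acetyl-6-[(2-ethoxy-4-oxocyclobut-1-en-1-yl)methyl]-3,5-dimethoxy-4,4-dimethylcyclohexa-2,5-dien-1-one
Conditions: ketene (gas stream from a ketene generator, excess), CH2Cl2, 0 °C → rt
Reagents that add atoms: ketene, C=C=O
Why: [2+2] cycloaddition of ketene with an alkoxyalkyne, the standard entry to 3-ethoxycyclobutenones: the alkyne carbon remote from oxygen attacks the ketene carbonyl carbon, which places the ring C arm on C2 and the ethoxy group on C3, while the push–pull enol ethers of ring C should be too electron-poor to react.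

**Step 12**
Reactants: 16 2-acetyl-6-[(2-ethoxy-4-oxocyclobut-1-en-1-yl)methyl]-3,5-dimethoxy-4,4-dimethylcyclohexa-2,5-dien-1-one (1.2 equiv); 10 2-butanoyl-6-(3-ethoxyprop-2-yn-1-yl)-3,5-dimethoxy-4,4-dimethylcyclohexa-2,5-dien-1-one
Product: 21 protected trimer phenol (ring B = 3,5-diethoxyphenol; ring A arm at B1; ring C arm at B3; B5 unsubstituted), via vinylketene 17 (not isolated), via 4-vinylcyclobutenone 18 (not isolated), via dienylketene 19 (not isolated), via cyclohexa-2,4-dienone 20 (not isolated)
Conditions: toluene (degassed), 85 °C, sealed tube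
Reagents that add atoms: none
Why: Proposed new method: heat should open 16 by 4π electrocyclic ring opening to (1-ethoxyvinyl)ketene 17, whose ketene C=C adds ynol ether 10 in a [2+2] step (bonds B6–B1 and B2–B3) to give 18; a second 4π opening gives dienylketene 19, which closes ring B by 6π electrocyclisation (bond B5–B6) to dienone 20 and tautomerises to phenol 21. The closest known reaction is the Danheiser benzannulation of alkyl-substituted cyclobutenones with alkoxy- or silyloxyalkynes to resorcinol monoethers; a 3-alkoxycyclobutenone, which is what produces the third oxygen of a phloroglucinol, has not been shown in it, and its vinylogous-ester stabilisation may slow the first ring opening. Ring B is therefore closed by a thermal 6π electrocyclisation of a ketene formed in place, not by an ionic condensation. No stereocentre remains in 21, since the quaternary carbon of racemic 18 is lost on ring opening. The step needs regioselective [2+2] addition, secured by the polarisation of the ynol ether: its carbon remote from oxygen, which bears the ring A arm, attacks the ketene carbonyl carbon, so the three oxygens fall on alternate ring carbons with the arms between them. The temperature is kept below the point where an ethyl ynol ether loses ethylene by retro-ene reaction, and both outer rings are fully O-methylated so that no hydroxyl group can capture a ketene.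

**Step 13**
Reactants: 21 protected trimer phenol; 5 butyryl chloride
Product: 22 butanoate ester of phenol 21
Conditions: Et3N, DMAP (cat.), CH2Cl2, 0 °C → rt
Reagents that add atoms: none
Why: DMAP-catalysed O-acylation of the single free phenol; every other oxygen is etherified.

**Step 14**
Reactants: 22 butanoate ester of phenol 21
Product: 23 1-[4,6-diethoxy-2-hydroxy-3-(ring A arm)-5-(ring C arm)phenyl]butan-1-one
Conditions: BF3·OEt2 (promoter, excess), ClCH2CH2Cl, rt → 50 °C; aq. NaOAc
Reagents that add atoms: none
Why: Fries rearrangement, in which the activated acyl group should move to B5, the only unsubstituted ring carbon and one that is ortho to the phenolic oxygen and ortho/para to the two ethoxy groups; BF3 has no nucleophilic counter-ion, so the methyl enol ethers should survive.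

**Step 15**
Reactants: 23 1-[4,6-diethoxy-2-hydroxy-3-(ring A arm)-5-(ring C arm)phenyl]butan-1-one
Product: 24 target, 2-butanoyl-6-[[3-[(5-acetyl-2,4-dihydroxy-3,3-dimethyl-6-oxocyclohexa-1,4-dien-1-yl)methyl]-5-butanoyl-2,4,6-trihydroxyphenyl]methyl]-3,5-dihydroxy-4,4-dimethylcyclohexa-2,5-dien-1-one
Conditions: BBr3 (12 equiv), CH2Cl2, −78 °C → rt; then H2O, 0 °C
Reagents that add atoms: none
Why: Lewis acid ether cleavage with BBr3 (oxygen complexation, then SN2 attack of bromide on methyl or ethyl), expected to take the four vinylogous methyl esters and the carbonyl-chelated B4 ethyl ether first and the B2 ethyl ether last; hydrolysis of the borates should give the target in the enol form drawn.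

**Compound list**
1 | ethoxyacetylene | CCOC#C | starting material
2 | lithium ethoxyacetylide | [Li]C#COCC | intermediate
3 | tributyl(ethoxyethynyl)stannane | CCCC[Sn](CCCC)(CCCC)C#COCC | intermediate
4 | phloroglucinol (benzene-1,3,5-triol) | Oc1cc(O)cc(O)c1 | starting material
5 | butyryl chloride | CCCC(Cl)=O | starting material
6 | 1-(2,4,6-trihydroxyphenyl)butan-1-one | CCCC(=O)c1c(O)cc(O)cc1O | intermediate
7 | 2-butanoyl-3,5-dihydroxy-4,4,6-trimethylcyclohexa-2,5-dien-1-one (one enol tautomer drawn) | CCCC(=O)C1=C(O)C(C)(C)C(O)=C(C)C1=O | intermediate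
8 | 2-butanoyl-3,5-dimethoxy-4,4,6-trimethylcyclohexa-2,5-dien-1-one | CCCC(=O)C1=C(OC)C(C)(C)C(OC)=C(C)C1=O | intermediate
9 | 2-(bromomethyl)-6-butanoyl-3,5-dimethoxy-4,4-dimethylcyclohexa-2,5-dien-1-one | CCCC(=O)C1=C(OC)C(C)(C)C(OC)=C(CBr)C1=O | intermediate
10 | 2-butanoyl-6-(3-ethoxyprop-2-yn-1-yl)-3,5-dimethoxy-4,4-dimethylcyclohexa-2,5-dien-1-one (ynol ether with ring A) | CCOC#CCC1=C(OC)C(C)(C)C(OC)=C(C(=O)CCC)C1=O | intermediate
11 | 1-(2,4,6-trihydroxyphenyl)ethan-1-one | CC(=O)c1c(O)cc(O)cc1O | starting material
12 | 2-acetyl-3,5-dihydroxy-4,4,6-trimethylcyclohexa-2,5-dien-1-one (one enol tautomer drawn) | CC(=O)C1=C(O)C(C)(C)C(O)=C(C)C1=O | intermediate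
13 | 2-acetyl-3,5-dimethoxy-4,4,6-trimethylcyclohexa-2,5-dien-1-one | CC(=O)C1=C(OC)C(C)(C)C(OC)=C(C)C1=O | intermediate
14 | 2-acetyl-6-(bromomethyl)-3,5-dimethoxy-4,4-dimethylcyclohexa-2,5-dien-1-one | CC(=O)C1=C(OC)C(C)(C)C(OC)=C(CBr)C1=O | intermediate
15 | 2-acetyl-6-(3-ethoxyprop-2-yn-1-yl)-3,5-dimethoxy-4,4-dimethylcyclohexa-2,5-dien-1-one (ynol ether with ring C) | CCOC#CCC1=C(OC)C(C)(C)C(OC)=C(C(C)=O)C1=O | intermediate
16 | 2-acetyl-6-[(2-ethoxy-4-oxocyclobut-1-en-1-yl)methyl]-3,5-dimethoxy-4,4-dimethylcyclohexa-2,5-dien-1-one (3-ethoxycyclobutenone with ring C arm on C2) | O=C1CC(OCC)=C1CC2=C(OC)C(C)(C)C(OC)=C(C(C)=O)C2=O | intermediate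
17 | vinylketene: 3-ethoxy-2-(ring C arm)buta-1,3-dien-1-one | O=C=C(CC1=C(OC)C(C)(C)C(OC)=C(C(C)=O)C1=O)C(OCC)=C | intermediate
18 | 4-vinylcyclobutenone (racemic): 3-ethoxy-4-(1-ethoxyvinyl)-2-(ring A arm)-4-(ring C arm)cyclobut-2-en-1-one | O=C1C(CC2=C(OC)C(C)(C)C(OC)=C(C(=O)CCC)C2=O)=C(OCC)C1(CC3=C(OC)C(C)(C)C(OC)=C(C(C)=O)C3=O)C(OCC)=C | intermediate
19 | dienylketene: 3,5-diethoxy-2-(ring A arm)-4-(ring C arm)hexa-1,3,5-trien-1-one, ketene and vinyl groups cis on the central double bond | O=C=C(CC1=C(OC)C(C)(C)C(OC)=C(C(=O)CCC)C1=O)/C(OCC)=C(CC2=C(OC)C(C)(C)C(OC)=C(C(C)=O)C2=O)\C(OCC)=C | intermediate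
20 | 3,5-diethoxy-2-(ring A arm)-4-(ring C arm)cyclohexa-2,4-dien-1-one (keto tautomer of 21) | O=C1CC(OCC)=C(CC2=C(OC)C(C)(C)C(OC)=C(C(C)=O)C2=O)C(OCC)=C1CC3=C(OC)C(C)(C)C(OC)=C(C(=O)CCC)C3=O | intermediate
21 | protected trimer phenol: 3,5-diethoxyphenol carrying the ring A arm at C2 (B1, between OH and OEt) and the ring C arm at C4 (B3, between the two OEt groups); C6 (B5) is C–H | Oc1cc(OCC)c(CC2=C(OC)C(C)(C)C(OC)=C(C(C)=O)C2=O)c(OCC)c1CC3=C(OC)C(C)(C)C(OC)=C(C(=O)CCC)C3=O | intermediate
22 | butanoate ester of phenol 21 | CCCC(=O)Oc1cc(OCC)c(CC2=C(OC)C(C)(C)C(OC)=C(C(C)=O)C2=O)c(OCC)c1CC3=C(OC)C(C)(C)C(OC)=C(C(=O)CCC)C3=O | intermediate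
23 | 1-[4,6-diethoxy-2-hydroxy-3-(ring A arm)-5-(ring C arm)phenyl]butan-1-one | CCCC(=O)c1c(O)c(CC3=C(OC)C(C)(C)C(OC)=C(C(=O)CCC)C3=O)c(OCC)c(CC2=C(OC)C(C)(C)C(OC)=C(C(C)=O)C2=O)c1OCC | intermediate
24 | 2-butanoyl-6-[[3-[(5-acetyl-2,4-dihydroxy-3,3-dimethyl-6-oxocyclohexa-1,4-dien-1-yl)methyl]-5-butanoyl-2,4,6-trihydroxyphenyl]methyl]-3,5-dihydroxy-4,4-dimethylcyclohexa-2,5-dien-1-one | CCCC(=O)C1=C(O)C(C)(C)C(O)=C(Cc2c(O)c(CC3=C(O)C(C)(C)C(O)=C(C(C)=O)C3=O)c(O)c(C(=O)CCC)c2O)C1=O | target

**Step count**
Total steps: 15.
Longest linear sequence: 9 steps (2, 3, 4, 5, 6, 12, 13, 14, 15; the ring C branch 7–11 followed by 12–15 is equally long).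

**Steps most likely to fail**

Step 12 (proposed new method). The vinylogous-ester stabilisation of 16 may slow the first ring opening so far that retro-ene loss of ethylene from ynol ether 10, or dimerisation of the vinylketene, overtakes the annulation. A ketene could also be captured by a dienone carbonyl of an outer ring. The fallback uses known chemistry, the C-alkylation of an acylphloroglucinol salt with an allylic bromide (as in C-prenylation). It sets out from butyrophenone 6 and bromides 14 and 9. The monosodium salt of 6 (NaOMe, MeOH, 0 °C, 6 in excess) should be alkylated by 14 at one of its two equivalent free ring carbons to give the mono-alkylated butyrophenone F1. A second C-alkylation of F1 with 9 under the same conditions should give the doubly alkylated butyrophenone F2, whose ring B is already the free butanoylphloroglucinol. BBr3 (CH2Cl2, −78 → 0 °C) would then remove the four methyl enol ethers. This path comes back to the route at target 24.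

Step 14. The Lewis acid may cause ipso attack at B1 or B3 with loss of an arm, plain de-acylation back to phenol 21, or partial loss of enol ether methyl groups. The fallback replaces the acyl shift by a Houben–Hoesch reaction and sets out from phenol 21. Butyronitrile with ZnCl2 and HCl gas in Et2O at 0 °C should attack B5 and precipitate the ketiminium chloride F3. Mild buffered aqueous hydrolysis (aq. NaOAc, 40 °C) should then give the ketone. This path comes back to the route at 23.

Step 15. The long exposure to BBr3 needed for the hindered B2 ethyl ether may cut or exchange the CH2 bridges between the rings (retro-Friedel–Crafts), or leave the de-ethylation incomplete. The fallback unmasks in two stages by different mechanisms and sets out from 23. Aqueous HCl in THF at 45 °C should hydrolyse the four vinylogous methyl esters by addition–elimination and give the ring B diethyl ether F4. BCl3 with n-Bu4NI (CH2Cl2, −78 → 0 °C) should then remove the two aryl ethyl ethers by iodide attack at low temperature. This path comes back to the route at 24.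

**Further compounds**
F1 | step 12 | 1-[3-(ring C arm)-2,4,6-trihydroxyphenyl]butan-1-one | CCCC(=O)c1c(O)cc(O)c(CC2=C(OC)C(C)(C)C(OC)=C(C(C)=O)C2=O)c1O
F2 | step 12 | 1-[3-(ring A arm)-5-(ring C arm)-2,4,6-trihydroxyphenyl]butan-1-one | CCCC(=O)c1c(O)c(CC2=C(OC)C(C)(C)C(OC)=C(C(=O)CCC)C2=O)c(O)c(CC3=C(OC)C(C)(C)C(OC)=C(C(C)=O)C3=O)c1O
F3 | step 14 | ketiminium chloride of 23 (C=NH2+ in place of the B5 ketone C=O) | [Cl-].CCCC(=[NH2+])c1c(O)c(CC3=C(OC)C(C)(C)C(OC)=C(C(=O)CCC)C3=O)c(OCC)c(CC2=C(OC)C(C)(C)C(OC)=C(C(C)=O)C2=O)c1OCC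
F4 | step 15 | 23 with all four enol ether methyl groups removed (outer rings as free enols, ring B still 4,6-diethoxy) | CCCC(=O)c1c(O)c(CC3=C(O)C(C)(C)C(O)=C(C(=O)CCC)C3=O)c(OCC)c(CC2=C(O)C(C)(C)C(O)=C(C(C)=O)C2=O)c1OCC
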